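**Plan**

Numbering: O1 and C2–C8a are the upper flavonoid unit (rings A and C, ring B on C2). The prefix F marks atoms of the flavan unit, which is joined through F-C8–C3 and F-O7–C2.
Enabling feature: ring A is a 2-acylphloroglucinol (acyl carbon C4 on C4a, oxygens on C5, C7 and C8a), which is a folded 3,5,7-trioxoheptanoate. C2 is a ketal carbon whose O1 is the C8a oxygen of that same ring.
Cuts, in retrosynthetic order: four O–benzyl bonds; C2–O1 (ring C) and C4a–C8a (ring A) together; C4–C4a (ester plus trianion of methyl 3,5-dioxohexanoate); C3–F-C8 and C2–F-O7 (flavan phenol plus aryl 2,3-dioxopropanoate).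
Forward order: naringenin gives the flavan rings once its C4 oxygen is removed. The dihydrofuran ring closes next, the six-carbon chain is joined to C4, rings A and C close in one operation, and hydrogenolysis ends the route.
Stereochemistry: F-C2 (S) comes from (S)-naringenin. C3 is set by a catalyst-controlled Friedel–Crafts addition to the Re face of the central carbonyl. C2 follows from C3 because only the cis-fused ketal can form.

Key step: step 11

Assumption: the sense of induction of the squaramide catalyst on 9 cannot be derived from a close analogue. The catalyst is used as the pseudo-enantiomer that exposes the Re face.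
Assumption: commercial (S)-naringenin is taken to be enantiomerically pure (to be checked by chiral HPLC). C2 of 12–17 is drawn as one epimer, although either epimer is equally serviceable.

**Step 1**
Reactants: 1 (S)-naringenin
Product: 3 (2S)-5-hydroxyflavan-7,4'-diyl bis(ethyl carbonate), via naringenin tris(ethyl carbonate) 2 (not isolated)
Conditions: ClCO2Et, Et3N, THF, 0 °C; filter; filtrate into NaBH4, H2O–THF, 0 °C → rt
Reagents that add atoms: ethyl chloroformate, CCOC(=O)Cl
Why: This is the ortho-hydroxyl-assisted reductive deoxygenation of aryl ketones, in which borohydride reduces C4=O, the peri carbonate moves from O5 to the new alkoxide and leaves to give an ortho-quinone methide that is reduced at C4, so that only F-O5 is freed and F-C2 is untouched.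

**Step 2**
Reactants: 3 (2S)-5-hydroxyflavan-7,4'-diyl bis(ethyl carbonate)
Product: 4 (2S)-5-benzyloxyflavan-7,4'-diyl bis(ethyl carbonate)
Conditions: BnOH, PPh3, DIAD, THF, 0 °C → rt
Reagents that add atoms: benzyl alcohol, OCc1ccccc1
Why: Mitsunobu etherification of the only free phenol runs under essentially neutral conditions, so the two aryl carbonates should neither cleave nor migrate.

**Step 3**
Reactants: 4 (2S)-5-benzyloxyflavan-7,4'-diyl bis(ethyl carbonate)
Product: 5 (2S)-5-benzyloxy-7,4'-dihydroxyflavan
Conditions: K2CO3 (0.2 equiv), MeOH, 0 °C → rt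
Reagents that add atoms: none
Why: Base-catalysed methanolysis (transesterification) of aryl carbonates is fast at low temperature, where ring opening of the 4'-phenoxide at F-C2 is not expected.

**Step 4**
Reactants: 6 4'-(benzyloxy)acetophenone
Product: 7 methyl 3-[4-(benzyloxy)phenyl]-3-oxopropanoate
Conditions: NaH, (MeO)2CO, THF, reflux; AcOH quench
Reagents that add atoms: dimethyl carbonate, COC(=O)OC
Why: The crossed Claisen condensation of an aryl methyl ketone enolate with dimethyl carbonate is driven by deprotonation of the β-keto ester.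

**Step 5**
Reactants: 7 methyl 3-[4-(benzyloxy)phenyl]-3-oxopropanoate
Product: 8 methyl 3-[4-(benzyloxy)phenyl]-2-diazo-3-oxopropanoate
Conditions: p-ABSA, Et3N, MeCN, 0 °C → rt
Reagents that add atoms: 4-acetamidobenzenesulfonyl azide, CC(=O)Nc1ccc(cc1)S(=O)(=O)N=[N+]=[N-]
Why: Regitz diazo transfer onto an active methylene is routine for β-keto esters.

**Step 6**
Reactants: 8 methyl 3-[4-(benzyloxy)phenyl]-2-diazo-3-oxopropanoate
Product: 9 methyl 3-[4-(benzyloxy)phenyl]-2,3-dioxopropanoate
Conditions: DMDO, acetone, 0 °C → rt; concentrate, use at once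
Reagents that add atoms: dimethyldioxirane, CC1(C)OO1
Why: Oxygen transfer from a dioxirane to the diazo carbon with loss of N2 is a known way to anhydrous 2,3-diketo esters and leaves only volatile by-products.

**Step 7**
Reactants: 10 dehydroacetic acid
Product: 11 methyl 3,5-dioxohexanoate
Conditions: Mg(OMe)2, MeOH, reflux; 1 M HCl work-up
Reagents that add atoms: magnesium methoxide, C[O-].C[O-].[Mg+2]; methanol, CO
Why: Methoxide removes the 3-acetyl group by retro-Claisen cleavage and opens the pyrone lactone, and the magnesium chelate protects the diketo ester from further cleavage.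

**Step 8**
Reactants: 5 (2S)-5-benzyloxy-7,4'-dihydroxyflavan; 9 methyl 3-[4-(benzyloxy)phenyl]-2,3-dioxopropanoate
Product: 13 methyl ketal hydroxy ester (2S,3S,F-2S), via C2 hemiketal 12 (not isolated)
Conditions: 9-amino-9-deoxy-epi-quinidine or -epi-quinine 3,5-bis(trifluoromethyl)phenyl squaramide (10 mol %, whichever pseudo-enantiomer delivers the drawn C3 configuration), 4 Å MS, CH2Cl2–toluene, −40 °C; then MeOH, HC(OMe)3, CSA (0.3 equiv), 0 °C → rt
Reagents that add atoms: methanol, CO
Why: Proposed new method: the quinuclidine nitrogen hydrogen-bonds to F-O7–H and raises the nucleophilicity of the ortho carbon F-C8 (less crowded than F-C6, which sits beside the benzyloxy group), while the squaramide N–H pair binds the central, most electrophilic carbonyl of 9 and exposes its Re face, so the catalyst sets C3 as S; F-O7 then adds to the aroyl carbonyl and acidic methanol fixes the hemiketal as the methyl ketal, any lactonisation onto the ester being reversed in methanol; the closest known reactions are the cinchona squaramide- or thiourea-catalysed ortho-hydroxyalkylation of electron-rich phenols and naphthols with trifluoropyruvates and isatins, and the uncatalysed condensation of ninhydrin with phenols to fused dihydrobenzofuran hemiketals.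

**Step 9**
Reactants: 13 methyl ketal hydroxy ester
Product: 14 O3,F-O4'-dibenzyl methyl ketal ester (2S,3S,F-2S)
Conditions: BnBr, NaH, Bu4NI (cat.), DMF, 0 °C → rt (BnBr charged before NaH)
Reagents that add atoms: benzyl bromide, BrCc1ccccc1
Why: One Williamson etherification caps the remaining phenol and the tertiary carbinol, and masking O3 is essential because a free C3 hydroxyl would later add to C5 of the chain and dehydrate to a 3(2H)-furanone.

**Step 10**
Reactants: 14 O3,F-O4'-dibenzyl methyl ketal ester; 11 methyl 3,5-dioxohexanoate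
Product: 16 triketo ester precursor (2S,3R,F-2S), via trilithium trianion 15 (not isolated)
Conditions: 11 (3 equiv), LDA (9.3 equiv), THF, −78 → 0 °C; then 14, 0 °C → rt; AcOH quench at −78 °C
Reagents that add atoms: none
Why: This is the Claisen-type C-acylation of a β-polycarbonyl polyanion at its terminal, most basic carbanion; 14 has no acidic hydrogen, lithium chelation between O3 and the ester carbonyl aids attack, and excess trianion absorbs the proton released by the more acidic product.

**Step 11**
Reactants: 16 triketo ester precursor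
Product: 18 tetrabenzyl ether of the target (2R,3R,F-2S), via acylphloroglucinol methyl ketal 17 (not isolated)
Conditions: NaOMe (6 equiv), MeOH–THF, 0 → 40 °C; cold 1 M HCl to pH 4, extract into CH2Cl2; then CSA (0.2 equiv), 5 Å MS, CH2Cl2, rt
Reagents that add atoms: none
Why: Methoxide converts 16 into its polyenolate, in which the ketone carbonyls are masked and the ester carbon C8a is the remaining electrophile; C4a, flanked by C4 and C5, adds to it, methoxide leaves and the cyclohexanetrione tautomerises irreversibly to phloroglucinol 17. This is the Claisen (C-acylation) mode known for 3,5,7-triketo esters under strongly basic conditions, which gives 2-acylphloroglucinols. Ring A closes 6-(enolendo)-exo-trig at the ester carbonyl, and ring C closes 6-exo-trig when acid ionises C2–OMe to an oxocarbenium ion, stabilised by F-O7 and the 4-benzyloxyphenyl group, that is captured by a ring A hydroxyl ortho to C4. C2 is the only new stereocentre and is governed by C3, because O1 is tethered through C4 and reaches only the face of C2 cis to C4 (a trans-fused pyranone–dihydrofuran is too strained), and because ketal exchange is reversible both C2 epimers of 16 converge on 2R. The step needs Claisen closure to win over aldol (C8 on C4), pyrone (O5 on C8a) and furanone closure: quaternary C3 shields C4, methoxide reopens any pyrone whereas aromatisation is final, and the O3 benzyl ether keeps that oxygen away from C5. The two hydroxyls ortho to the acyl group interchange by rotation about C4–C4a, so the second closure raises no regiochemical question.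

**Step 12**
Reactants: 18 tetrabenzyl ether of the target
Product: 19 CNP0208300.2 (2R,3R,F-2S)
Conditions: H2 (1 atm), Pd(OH)2/C, THF–MeOH, rt
Reagents that add atoms: none
Why: Catalytic hydrogenolysis cleaves the four O–CH2Ph bonds, while the hindered tertiary C3–O bond, the C2 ketal, the cyclic benzylic ether at F-C2 and the hydrogen-bonded aryl ketone are expected to persist at one atmosphere.

**Compound list**

1 | (S)-naringenin, (2S)-5,7-dihydroxy-2-(4-hydroxyphenyl)chroman-4-one | O=C1C[C@@H](c2ccc(O)cc2)Oc2cc(O)cc(O)c21 | starting material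
2 | (S)-naringenin 5,7,4'-tris(ethyl carbonate) | O=C1C[C@@H](c2ccc(OC(=O)OCC)cc2)Oc2cc(OC(=O)OCC)cc(OC(=O)OCC)c21 | intermediate
3 | (2S)-5-hydroxyflavan-7,4'-diyl bis(ethyl carbonate) | C1C[C@@H](c2ccc(OC(=O)OCC)cc2)Oc2cc(OC(=O)OCC)cc(O)c21 | intermediate
4 | (2S)-5-benzyloxyflavan-7,4'-diyl bis(ethyl carbonate) | C1C[C@@H](c2ccc(OC(=O)OCC)cc2)Oc2cc(OC(=O)OCC)cc(OCc3ccccc3)c21 | intermediate
5 | (2S)-5-benzyloxy-7,4'-dihydroxyflavan | C1C[C@@H](c2ccc(O)cc2)Oc2cc(O)cc(OCc3ccccc3)c21 | intermediate
6 | 4'-(benzyloxy)acetophenone | CC(=O)c1ccc(OCc2ccccc2)cc1 | starting material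
7 | methyl 3-[4-(benzyloxy)phenyl]-3-oxopropanoate | COC(=O)CC(=O)c1ccc(OCc2ccccc2)cc1 | intermediate
8 | methyl 3-[4-(benzyloxy)phenyl]-2-diazo-3-oxopropanoate | COC(=O)C(=[N+]=[N-])C(=O)c1ccc(OCc2ccccc2)cc1 | intermediate
9 | methyl 3-[4-(benzyloxy)phenyl]-2,3-dioxopropanoate | COC(=O)C(=O)C(=O)c1ccc(OCc2ccccc2)cc1 | intermediate
10 | dehydroacetic acid | CC(=O)C1=C(O)C=C(C)OC1=O | starting material
11 | methyl 3,5-dioxohexanoate | CC(=O)CC(=O)CC(=O)OC | intermediate
12 | C2 hemiketal (2S,3S,F-2S): methyl 2,3-dihydroxy-2-[4-(benzyloxy)phenyl]-2,3-dihydrobenzofuran-3-carboxylate whose benzo ring is ring A of flavan 5 (F-O7 on C2, F-C8 on C3); C2 epimers equilibrate | O[C@@]2(c3ccc(OCc5ccccc5)cc3)Oc3cc(OCc5ccccc5)c4c(c3[C@]2(C(=O)OC)O)O[C@H](c1ccc(O)cc1)CC4 | intermediate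
13 | methyl ketal hydroxy ester (2S,3S,F-2S): as 12 with OMe in place of the C2 hydroxyl | CO[C@@]2(c3ccc(OCc5ccccc5)cc3)Oc3cc(OCc5ccccc5)c4c(c3[C@]2(C(=O)OC)O)O[C@H](c1ccc(O)cc1)CC4 | intermediate
14 | O3,F-O4'-dibenzyl methyl ketal ester (2S,3S,F-2S): as 13 with benzyl ethers on the C3 oxygen and on the flavan 4'-oxygen | CO[C@@]2(c3ccc(OCc5ccccc5)cc3)Oc3cc(OCc5ccccc5)c4c(c3[C@]2(C(=O)OC)OCc5ccccc5)O[C@H](c1ccc(OCc5ccccc5)cc1)CC4 | intermediate
15 | trilithium trianion of methyl 3,5-dioxohexanoate | C=C([O-])C=C([O-])C=C([O-])OC.[Li+].[Li+].[Li+] | intermediate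
16 | triketo ester precursor (2S,3R,F-2S): as 14 with C3 bearing the chain C(=O)CH2C(=O)CH2C(=O)CH2CO2Me (C4 to C8a) in place of the ester | CO[C@@]2(c3ccc(OCc5ccccc5)cc3)Oc3cc(OCc5ccccc5)c4c(c3[C@]2(C(=O)CC(=O)CC(=O)CC(=O)OC)OCc5ccccc5)O[C@H](c1ccc(OCc5ccccc5)cc1)CC4 | intermediate
17 | acylphloroglucinol methyl ketal (2S,3R,F-2S): as 16 with the chain folded to a 2,4,6-trihydroxybenzoyl group on C3 | CO[C@@]2(c3ccc(OCc5ccccc5)cc3)Oc3cc(OCc5ccccc5)c4c(c3[C@]2(C(=O)c6c(O)cc(O)cc6O)OCc5ccccc5)O[C@H](c1ccc(OCc5ccccc5)cc1)CC4 | intermediate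
18 | tetrabenzyl ether of the target (2R,3R,F-2S): benzyl on O3, O4', F-O5 and F-O4'; ring A hydroxyls free | O=C1c2c(O)cc(O)cc2O[C@@]2(c3ccc(OCc5ccccc5)cc3)Oc3cc(OCc5ccccc5)c4c(c3[C@@]12OCc5ccccc5)O[C@H](c1ccc(OCc5ccccc5)cc1)CC4 | intermediate
19 | CNP0208300.2 (2R,3R,F-2S) | O=C1c2c(O)cc(O)cc2O[C@@]2(c3ccc(O)cc3)Oc3cc(O)c4c(c3[C@@]12O)O[C@H](c1ccc(O)cc1)CC4 | target

**Step count**

Total step count: 12.
Longest linear sequence: 8 (steps 1, 2, 3, 8, 9, 10, 11, 12).

**Steps most likely to fail**

Step 8. Facial selectivity at the central carbonyl may be poor, an uncatalysed background addition may compete, or part of the attack may go through F-C6. The fallback sets out from 5 and 9 and comes back at 13. The two are condensed without a chiral catalyst in AcOH at rt, which is the classical condensation of vicinal tricarbonyl compounds with electron-rich phenols. This forms 12 together with the 3-epi hemiketal F1. Ketalisation with MeOH, HC(OMe)3 and CSA turns the pair into 13 and the 3-epi methyl ketal F2. Because F-C2 is fixed, these two are diastereomers and are separated by chromatography or crystallisation. Stereocontrol is thus replaced by separation on the resident stereocentre.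

Step 10. Acyl transfer to the ester on quaternary C3 may be too slow, so the trianion may decay or merely be protonated on work-up. The fallback sets out from 14 and comes back at 16, and it exchanges acyl substitution for carbonyl addition followed by oxidation. i-Bu2AlH in CH2Cl2 at −78 °C reduces the ester to the aldehyde F3. Trianion 15 adds to F3 at −78 °C to give the aldol adduct F4 as a mixture of C4 carbinol epimers. Dess–Martin periodinane buffered with NaHCO3 then oxidises the β-hydroxy ketone to the 1,3-diketone 16.

Step 11. Chain cleavage by retro-Claisen attack of methoxide, or pyrone closure, may outrun C-acylation. The fallback sets out from 14 by way of the aldehyde F3 described above and comes back at 17. Ring A is bought ready-made rather than folded.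
- Phloroglucinol with MOMCl and i-Pr2NEt gives 1,3,5-tris(methoxymethoxy)benzene F5.
- n-BuLi in THF at 0 °C gives 2,4,6-tris(methoxymethoxy)phenyllithium F6 by directed ortho-lithiation.
- Addition of F6 to F3 gives the carbinol F7.
- Dess–Martin periodinane gives the aryl ketone F8.
- TsOH·H2O in MeOH at 40 °C removes the three phenolic MOM groups to give 17, which closes to 18 under the acid conditions of step 11.

**Further compounds**

F1 | step 8 | 3-epi hemiketal (C3 epimer of 12) | O[C@]2(c3ccc(OCc5ccccc5)cc3)Oc3cc(OCc5ccccc5)c4c(c3[C@@]2(C(=O)OC)O)O[C@H](c1ccc(O)cc1)CC4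
F2 | step 8 | 3-epi methyl ketal (C3 epimer of 13) | CO[C@]2(c3ccc(OCc5ccccc5)cc3)Oc3cc(OCc5ccccc5)c4c(c3[C@@]2(C(=O)OC)O)O[C@H](c1ccc(O)cc1)CC4
F3 | step 10 | aldehyde (14 with CHO in place of CO2Me) | CO[C@@]2(c3ccc(OCc5ccccc5)cc3)Oc3cc(OCc5ccccc5)c4c(c3[C@]2(C=O)OCc5ccccc5)O[C@H](c1ccc(OCc5ccccc5)cc1)CC4
F4 | step 10 | aldol adduct (16 with CHOH at C4, both epimers) | CO[C@@]2(c3ccc(OCc5ccccc5)cc3)Oc3cc(OCc5ccccc5)c4c(c3[C@]2(C(O)CC(=O)CC(=O)CC(=O)OC)OCc5ccccc5)O[C@H](c1ccc(OCc5ccccc5)cc1)CC4
F5 | step 11 | 1,3,5-tris(methoxymethoxy)benzene | COCOc1cc(OCOC)cc(OCOC)c1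
F6 | step 11 | 2,4,6-tris(methoxymethoxy)phenyllithium | [Li]c1c(OCOC)cc(OCOC)cc1OCOC
F7 | step 11 | carbinol from F6 and F3 (both C4 epimers) | CO[C@@]2(c3ccc(OCc5ccccc5)cc3)Oc3cc(OCc5ccccc5)c4c(c3[C@]2(C(O)c6c(OCOC)cc(OCOC)cc6OCOC)OCc5ccccc5)O[C@H](c1ccc(OCc5ccccc5)cc1)CC4
F8 | step 11 | aryl ketone (17 with three MOM ethers on ring A) | CO[C@@]2(c3ccc(OCc5ccccc5)cc3)Oc3cc(OCc5ccccc5)c4c(c3[C@]2(C(=O)c6c(OCOC)cc(OCOC)cc6OCOC)OCc5ccccc5)O[C@H](c1ccc(OCc5ccccc5)cc1)CC4
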